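**Retrosynthetic overview**

1. Germacrane numbering is used throughout: C1 ring ketone, C2=C3 enol-ether alkene, C4=C5 Z-alkene, C6(O)/C7 lactone fusion, C8 ester carbinol, C9 free carbinol, C10 quaternary O-bearing carbon.
2. Enabling feature: the furanone atoms O–C10–C1(=O)–C2H=C3 are the cyclodehydrated hydrate, hence an isomer, of a 4-hydroxy-2-ynone HO–C10–C1≡C2–C3(=O). C3 lies between sp2 C4 and C2, so it can be CO inserted between a C4 vinyl iodide and a terminal C1≡C2 alkyne.
3. Key disconnection: 30 ⇒ monocyclic iodo-alkynyl diol 27 + CO. One palladium-catalysed operation closes the ten-membered carbocycle (C4–C3–C2) and then, as the last ring, the furanone (O10–C3).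
4. 27 ⇒ cis-α-methylene-γ-butyrolactone (first ring) by indium Barbier allylation of (Z)-3-iodobut-2-enal 17 with allylic bromide 14. The ester comes from acid 25.
5. 14 ⇒ (S)-glyceraldehyde acetonide 1. Its one stereocentre (C8) relays C9/C10 (dihydroxylation) and C6/C7 (allylation). Ring order: lactone, carbocycle, furanone.

Key step: step 20

Remark: aldehyde 1 is taken as the purchasable L-series compound and is used freshly distilled. Carbinol centres that are erased in the following step (in 13 and 23) are carried as mixtures.

**Route**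

Step 1
Reactants: 1 (S)-2,2-dimethyl-1,3-dioxolane-4-carbaldehyde; 2 ethyl 2-(triphenylphosphoranylidene)propanoate
Product: 3 ethyl (2E)-3-[(4R)-2,2-dimethyl-1,3-dioxolan-4-yl]-2-methylprop-2-enoate
Conditions: CH2Cl2, 0 °C to rt
Reagents that add atoms: none
Why: Wittig olefination with a stabilised α-methyl ylide should give the E-enoate (C8 trans to the ester) under neutral conditions that do not epimerise the bought stereocentre C8.

Step 2
Reactants: 3 enoate
Product: 4 ethyl (2R,3S)-3-[(4S)-2,2-dimethyl-1,3-dioxolan-4-yl]-2,3-dihydroxy-2-methylpropanoate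
Conditions: OsO4 (cat.), (DHQ)2PHAL (cat.), NMO, acetone/H2O, 0 °C
Reagents that add atoms: N-methylmorpholine N-oxide, C[N+]1([O-])CCOCC1; water, O
Why: Upjohn syn-dihydroxylation sets C9 and C10 in one event, since the E geometry fixes their threo relation and 1,3-allylic strain with the cis methyl group puts H-8 in the alkene plane so that OsO4 attacks anti to the allylic oxygen (erythro C8/C9), a bias the matched ligand reinforces.

Step 3
Reactants: 4 diol ester
Product: 5 ethyl (4R,5S)-5-[(4S)-2,2-dimethyl-1,3-dioxolan-4-yl]-2,2,4-trimethyl-1,3-dioxolane-4-carboxylate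
Conditions: Me2C(OMe)2, CSA (cat.), CH2Cl2, rt
Reagents that add atoms: 2,2-dimethoxypropane, COC(C)(C)OC
Why: Acid-catalysed transketalisation closes the trans-dioxolane on the secondary/tertiary C9/C10 diol and touches no stereocentre.

Step 4
Reactants: 5 bis-acetonide ester
Product: 6 (4R,5S)-5-[(4S)-2,2-dimethyl-1,3-dioxolan-4-yl]-2,2,4-trimethyl-1,3-dioxolane-4-carbaldehyde
Conditions: iBu2AlH, CH2Cl2, −78 °C; aq. potassium sodium tartrate
Reagents that add atoms: none
Why: Partial ester reduction stops at the tetrahedral aluminium hemiacetal at low temperature, and the aldehyde released on work-up cannot epimerise because C10 is fully substituted.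

Step 5
Reactants: 6 aldehyde
Product: 7 (4S,5S)-5-[(4S)-2,2-dimethyl-1,3-dioxolan-4-yl]-4-ethynyl-2,2,4-trimethyl-1,3-dioxolane
Conditions: MeC(O)C(N2)P(O)(OMe)2, K2CO3, MeOH, 0 °C to rt
Reagents that add atoms: dimethyl (1-diazo-2-oxopropyl)phosphonate, COP(=O)(OC)C(=[N+]=[N-])C(C)=O
Why: Ohira–Bestmann (Seyferth–Gilbert) homologation turns the non-enolisable aldehyde into the terminal alkyne C1≡C2 under mild base that leaves both acetonides intact.

Step 6
Reactants: 7 alkynyl bis-acetonide
Product: 8 (1S)-1-[(4S,5S)-5-ethynyl-2,2,5-trimethyl-1,3-dioxolan-4-yl]ethane-1,2-diol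
Conditions: AcOH/H2O (7:3), 40 °C
Reagents that add atoms: none
Why: Selective acetal hydrolysis, in which the terminal, less substituted dioxolane should be cleaved faster than the internal trans-dioxolane that is stabilised by the fully substituted, electron-poor propargylic C10.

Step 7
Reactants: 8 diol
Product: 9 bis(triethylsilyl) ether of 8 (O7 and O8 silylated)
Conditions: Et3SiCl, imidazole, DMAP (cat.), CH2Cl2, 0 °C to rt
Reagents that add atoms: chlorotriethylsilane, CC[Si](Cl)(CC)CC
Why: Standard silyl ether formation on the primary and the secondary hydroxyl, with no stereocentre involved.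

Step 8
Reactants: 9 bis-silyl ether
Product: 10 (2R)-2-[(4S,5S)-5-ethynyl-2,2,5-trimethyl-1,3-dioxolan-4-yl]-2-(triethylsilyloxy)acetaldehyde
Conditions: (COCl)2, DMSO, CH2Cl2, −78 to −30 °C; Et3N, −78 °C to 0 °C
Reagents that add atoms: none
Why: Swern conditions are known to convert primary triethylsilyl ethers directly into aldehydes while secondary ones survive, so C7 is oxidised and O8 stays protected in one step, and the cold amine quench spares the α-stereocentre C8.

Step 9
Reactants: 10 aldehyde; 11 methyl propiolate
Product: 13 Baylis–Hillman-type alcohol (methyl 3-hydroxy-2-methylidenebutanoate carrying 4-OSiEt3 and the dioxolane of 10; both C7 carbinol epimers), via vinylalane 12 (not isolated)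
Conditions: iBu2AlH, NMO, THF, 0 °C, then 11; then 10, 0 °C to rt
Reagents that add atoms: none
Why: Hydroalumination of the propiolate gives the α-aluminated acrylate, whose 1,2-addition to the aldehyde (vinylalumination, a stoichiometric Morita–Baylis–Hillman equivalent) is fast enough at 0 °C to avoid epimerisation at C8, and the new carbinol C7 is erased in step 10.

Step 10
Reactants: 13 allylic alcohol
Product: 14 methyl (2Z,4S)-2-(bromomethyl)-4-[(4S,5S)-5-ethynyl-2,2,5-trimethyl-1,3-dioxolan-4-yl]-4-(triethylsilyloxy)but-2-enoate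
Conditions: NBS, Me2S, CH2Cl2, 0 °C to rt
Reagents that add atoms: N-bromosuccinimide, O=C1CCC(=O)N1Br
Why: SN2' displacement of the sulfonium-activated alcohol by bromide (Corey–Kim-type activation) transposes the alkene and should give the Z-bromide (C8 cis to CH2Br), because this avoids 1,3-allylic strain between C8 and the ester.

Step 11
Reactants: 15 but-2-yn-1-ol
Product: 16 (Z)-3-iodobut-2-en-1-ol
Conditions: NaAlH2(OCH2CH2OMe)2, THF, 0 °C to rt; I2, −78 to 0 °C
Reagents that add atoms: iodine, II
Why: Hydroxyl-directed trans-hydroalumination places aluminium on C4 in a five-membered alkoxyaluminate, and iodinolysis with retention gives the Z-vinyl iodide that becomes the Z C4=C5 alkene.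

Step 12
Reactants: 16 iodo alcohol
Product: 17 (Z)-3-iodobut-2-enal
Conditions: MnO2, CH2Cl2, rt, dark; used crude
Reagents that add atoms: none
Why: Allylic oxidation with MnO2 is neutral and should not isomerise the Z-alkene.

Step 13
Reactants: 14 allylic bromide; 17 iodo enal
Product: 19 cis-lactone (3-methylideneoxolan-2-one with a 5-[(Z)-2-iodoprop-1-enyl] group and a 4-[CH(OSiEt3)-dioxolanyl] group; H-6/H-7 cis; C6–C10 arranged as in 30), via hydroxy ester 18 (not isolated)
Conditions: In powder, THF/H2O (4:1), rt; then PPTS (cat.), benzene, 50 °C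
Reagents that add atoms: none
Why: Barbier allylation then lactonisation, in which the 2-ester keeps the allylindium Z so that the chair transition state gives the syn adduct and hence the cis-lactone (C6/C7), while 1,3-allylic strain turns H-8 towards CH2In and the aldehyde attacks C7 anti to the bulky C9 dioxolane, relaying C8 to C7 and C6 in one event.

Step 14
Reactants: 19 silyl ether
Product: 20 C8 alcohol (19 with free O8–H)
Conditions: HF·pyridine, pyridine, THF, 0 °C
Reagents that add atoms: none
Why: Buffered fluoride desilylation removes the secondary triethylsilyl ether and leaves acetonide, vinyl iodide, alkyne and lactone untouched.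

Step 15
Reactants: 21 tert-butyl acrylate; 22 acetaldehyde
Product: 23 tert-butyl 3-hydroxy-2-methylidenebutanoate (racemic)
Conditions: DABCO (cat.), neat, rt
Reagents that add atoms: none
Why: Morita–Baylis–Hillman reaction of an unhindered aliphatic aldehyde with an acrylate, whose racemic carbinol centre is erased in step 16.

Step 16
Reactants: 23 Baylis–Hillman alcohol
Product: 24 tert-butyl (E)-2-(acetoxymethyl)but-2-enoate
Conditions: AcOH, PPh3, DIAD, THF, −20 °C to rt
Reagents that add atoms: acetic acid, CC(=O)O
Why: The Mitsunobu reaction of Baylis–Hillman alcohols is known to run in the SN2' sense, giving the primary acetate and the E-alkene (methyl trans to the ester) that minimises 1,3-allylic strain.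

Step 17
Reactants: 24 tert-butyl ester
Product: 25 (E)-2-(acetoxymethyl)but-2-enoic acid
Conditions: TFA/CH2Cl2 (1:4), 0 °C to rt
Reagents that add atoms: none
Why: Acidolysis of the tert-butyl ester (loss of isobutene) frees the acid without touching the acetate or the alkene geometry.

Step 18
Reactants: 20 C8 alcohol; 25 acid
Product: 26 C8 ester (20 acylated on O8 by 25; 9,10-acetonide retained)
Conditions: 2-methyl-6-nitrobenzoic anhydride, DMAP, Et3N, CH2Cl2, rt
Reagents that add atoms: none
Why: Shiina esterification (mixed-anhydride activation with nucleophilic catalysis) acylates the only free hydroxyl with retention at C8, and the thermodynamic E-alkene of the acid is safe from isomerisation.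

Step 19
Reactants: 26 ester acetonide
Product: 27 iodo-alkynyl diol (26 with free O9–H and O10–H)
Conditions: TFA/H2O (9:1), CH2Cl2, 0 °C
Reagents that add atoms: none
Why: Acid hydrolysis of the remaining acetonide frees both hydroxyls, while esters, allylic acetate, vinyl iodide and alkyne should tolerate cold aqueous TFA and no stereocentre is affected.

Step 20
Reactants: 27 iodo-alkynyl diol
Product: 30 target CNP0231561.2, via macrocyclic ynone 28 (not isolated), via hydroxy diketone 29 (not isolated)
Conditions: Pd(PPh3)4 (10 mol %), CuI (10 mol %), CO (1 atm), Et3N/THF, 40 °C, slow addition of 27 (final 1 mM); then H2O (5 vol %), 45 °C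
Reagents that add atoms: carbon monoxide, [C-]#[O+]; water, O
Why: Proposed new method: zerovalent palladium inserts into the C4–I bond of 27, CO insertion gives the (Z)-enoylpalladium iodide, the copper acetylide of the C1≡C2 terminus transmetalates and reductive elimination delivers the ten-membered 4-hydroxy-2-ynone 28, whose bent conjugated alkyne then takes up water at C1 under amine catalysis to give 29, after which O10 adds to the C3 carbonyl and water is lost again, so that water is only a shuttle and the furanone is formally an isomer of 28. The closest known reaction types are the intermolecular carbonylative Sonogashira coupling of vinyl and aryl iodides with tertiary propargylic alcohols, which in aqueous amine runs on to 2,2-dialkyl-3(2H)-furanones, the carbonylative Stille macrocyclisation, and the intramolecular Sonogashira closure of strained ten-membered enynes, and only their union in one medium-ring event is new. Modes of closure: the carbocycle closes first by C2–C3 reductive elimination from an eleven-membered acyl(alkynyl)palladacycle, and the furanone closes last by 5-exo-trig attack of O10 on C3 followed by dehydration, driven by release of the alkyne strain and by formation of the vinylogous ester. No stereocentre is created: C6 to C10 come unchanged from 27, C10 keeps its configuration because its C–O bond is never broken, and the Z geometry of C4=C5 is retained through oxidative addition and insertion. The step needs ring closure over oligomerisation, which the cis-lactone and the Z-alkene (both arms on one face), the fully substituted C10 and slow addition secure, and carbonylative over direct coupling, which is secured because direct coupling would have to form a nine-membered enyne. It also needs C–I over allylic C–O activation (vinyl iodides add far faster and no soft nucleophile is present to trap an allyl complex), acetylide over O9–H or methylene-lactone capture of the acylpalladium (acetylide transfer should outrun alcoholysis to an eight-membered lactone and insertion to a strained bridged bicycle), and O10 over O9 in the last closure (a five-membered hemiketal at a fully substituted carbon against a dihydropyranone bridged by an eight-membered ring).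

**Compound list**

1 | (S)-2,2-dimethyl-1,3-dioxolane-4-carbaldehyde | O=C[C@@H]1COC(C)(C)O1 | starting material
2 | ethyl 2-(triphenylphosphoranylidene)propanoate | CCOC(=O)C(C)=P(c1ccccc1)(c1ccccc1)c1ccccc1 | starting material
3 | ethyl (2E)-3-[(4R)-2,2-dimethyl-1,3-dioxolan-4-yl]-2-methylprop-2-enoate | CCOC(=O)/C(C)=C/[C@@H]1COC(C)(C)O1 | intermediate
4 | ethyl (2R,3S)-3-[(4S)-2,2-dimethyl-1,3-dioxolan-4-yl]-2,3-dihydroxy-2-methylpropanoate | CCOC(=O)[C@](C)(O)[C@@H](O)[C@@H]1COC(C)(C)O1 | intermediate
5 | ethyl (4R,5S)-5-[(4S)-2,2-dimethyl-1,3-dioxolan-4-yl]-2,2,4-trimethyl-1,3-dioxolane-4-carboxylate | CCOC(=O)[C@]1(C)OC(C)(C)O[C@H]1[C@@H]2COC(C)(C)O2 | intermediate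
6 | (4R,5S)-5-[(4S)-2,2-dimethyl-1,3-dioxolan-4-yl]-2,2,4-trimethyl-1,3-dioxolane-4-carbaldehyde | O=C[C@]1(C)OC(C)(C)O[C@H]1[C@@H]2COC(C)(C)O2 | intermediate
7 | (4S,5S)-5-[(4S)-2,2-dimethyl-1,3-dioxolan-4-yl]-4-ethynyl-2,2,4-trimethyl-1,3-dioxolane | C#C[C@]1(C)OC(C)(C)O[C@H]1[C@@H]2COC(C)(C)O2 | intermediate
8 | (1S)-1-[(4S,5S)-5-ethynyl-2,2,5-trimethyl-1,3-dioxolan-4-yl]ethane-1,2-diol | C#C[C@]1(C)OC(C)(C)O[C@H]1[C@@H](O)CO | intermediate
9 | bis(triethylsilyl) ether of 8 | C#C[C@]1(C)OC(C)(C)O[C@H]1[C@@H](O[Si](CC)(CC)CC)CO[Si](CC)(CC)CC | intermediate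
10 | (2R)-2-[(4S,5S)-5-ethynyl-2,2,5-trimethyl-1,3-dioxolan-4-yl]-2-(triethylsilyloxy)acetaldehyde | C#C[C@]1(C)OC(C)(C)O[C@H]1[C@@H](O[Si](CC)(CC)CC)C=O | intermediate
11 | methyl propiolate | C#CC(=O)OC | starting material
12 | methyl 2-(diisobutylalumanyl)prop-2-enoate | C=C(C(=O)OC)[Al](CC(C)C)CC(C)C | intermediate
13 | methyl (4S)-4-[(4S,5S)-5-ethynyl-2,2,5-trimethyl-1,3-dioxolan-4-yl]-3-hydroxy-2-methylidene-4-(triethylsilyloxy)butanoate, both C3 epimers | C#C[C@]1(C)OC(C)(C)O[C@H]1[C@@H](O[Si](CC)(CC)CC)C(O)C(=C)C(=O)OC | intermediate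
14 | methyl (2Z,4S)-2-(bromomethyl)-4-[(4S,5S)-5-ethynyl-2,2,5-trimethyl-1,3-dioxolan-4-yl]-4-(triethylsilyloxy)but-2-enoate | C#C[C@]1(C)OC(C)(C)O[C@H]1[C@@H](O[Si](CC)(CC)CC)/C=C(\CBr)C(=O)OC | intermediate
15 | but-2-yn-1-ol | CC#CCO | starting material
16 | (Z)-3-iodobut-2-en-1-ol | OC/C=C(/C)I | intermediate
17 | (Z)-3-iodobut-2-enal | O=C/C=C(/C)I | intermediate
18 | open-chain syn hydroxy ester (free O6–H, C12 methyl ester, 8-OSiEt3, 9,10-acetonide) | COC(=O)C(=C)[C@@H]([C@@H](O)/C=C(/C)I)[C@H](O[Si](CC)(CC)CC)[C@@H]1OC(C)(C)O[C@@]1(C)C#C | intermediate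
19 | 6,7-cis α-methylene-γ-butyrolactone with C4 vinyl iodide, 8-OSiEt3, 9,10-acetonide and C1≡C2 alkyne | C=C1C(=O)O[C@@H](/C=C(/C)I)[C@H]1[C@H](O[Si](CC)(CC)CC)[C@@H]2OC(C)(C)O[C@@]2(C)C#C | intermediate
20 | C8 alcohol derived from 19 | C=C1C(=O)O[C@@H](/C=C(/C)I)[C@H]1[C@H](O)[C@@H]2OC(C)(C)O[C@@]2(C)C#C | intermediate
21 | tert-butyl acrylate | C=CC(=O)OC(C)(C)C | starting material
22 | acetaldehyde | CC=O | starting material
23 | tert-butyl 3-hydroxy-2-methylidenebutanoate (racemic) | CC(O)C(=C)C(=O)OC(C)(C)C | intermediate
24 | tert-butyl (E)-2-(acetoxymethyl)but-2-enoate | C/C=C(\COC(C)=O)C(=O)OC(C)(C)C | intermediate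
25 | (E)-2-(acetoxymethyl)but-2-enoic acid | C/C=C(\COC(C)=O)C(=O)O | intermediate
26 | 8-O-[(E)-2-(acetoxymethyl)but-2-enoyl] derivative of 20 | C=C1C(=O)O[C@@H](/C=C(/C)I)[C@H]1[C@H](OC(=O)/C(=C/C)COC(C)=O)[C@@H]2OC(C)(C)O[C@@]2(C)C#C | intermediate
27 | 9,10-diol derived from 26 (vinyl iodide, tertiary propargylic alcohol) | C=C1C(=O)O[C@@H](/C=C(/C)I)[C@H]1[C@H](OC(=O)/C(=C/C)COC(C)=O)[C@H](O)[C@@](C)(O)C#C | intermediate
28 | ten-membered 9,10-dihydroxy-3-oxo-1-yne (4-hydroxy-2-ynone) fused to the lactone | C=C1C(=O)O[C@H]2/C=C(/C)C(=O)C#C[C@](C)(O)[C@@H](O)[C@@H](OC(=O)/C(=C/C)COC(C)=O)[C@@H]12 | intermediate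
29 | ten-membered 9,10-dihydroxy-1,3-dione | C=C1C(=O)O[C@H]2/C=C(/C)C(=O)CC(=O)[C@](C)(O)[C@@H](O)[C@@H](OC(=O)/C(=C/C)COC(C)=O)[C@@H]12 | intermediate
30 | (6S,7S,8S,9S,10R)-8-[(E)-2-(acetoxymethyl)but-2-enoyloxy]-9-hydroxy-1-oxo-3,10-epoxygermacra-2,4Z,11(13)-trien-12,6-olide | C=C1C(=O)O[C@H]2/C=C(/C)C3=CC(=O)[C@](C)(O3)[C@@H](O)[C@@H](OC(=O)/C(=C/C)COC(C)=O)[C@@H]12 | target

**Step count and risks**

Total step count: 20. Longest linear sequence: 15 (steps 1–10, 13, 14, 18, 19, 20).

**Step 20 (the labelled step).**
- What may go wrong: oligomerisation instead of ring closure; interception of the acylpalladium by water or by the methylene lactone; slow ionisation of the side-chain allylic acetate by zerovalent palladium; or hydration of 28 that is too slow.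
- Fallback: this uses known chemistry only. The carbocycle is closed by nucleophilic alkynylation of an aldehyde instead of acyl transfer, and the furanone is still closed last. Setting out from 26, Stille coupling with Bu3SnCH2OH (Pd2(dba)3, AsPh3, NMP) gives the (Z)-allylic alcohol F1. MnO2 then gives the (Z)-enal F2, and NIS with AgNO3 (cat.) gives the iodoalkyne F3. Nozaki–Hiyama–Kishi closure (CrCl2, NiCl2 cat., THF, high dilution), a reaction type proven for strained ten-membered cycloalkynes, gives the macrocyclic propargylic alcohol F4. Dess–Martin periodinane gives the ynone acetonide F5, and cold aqueous TFA frees the diol. The sequence comes back to the route at 28, which is now isolated and isomerised to 30 with Ph3PAuNTf2 (cat.) in wet toluene, the known monovalent-gold cycloisomerisation of 4-hydroxy-2-ynones to 3(2H)-furanones.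

**Step 13.**
- What may go wrong: poor facial selectivity at C7; erosion of the syn selectivity through E/Z equilibration of the allylindium; or 1,4-elimination of the silyloxy group from the allylmetal.
- Fallback: a configurationally stable allylboronate and catalyst control replace a fluxional allylmetal and substrate control. Setting out from 13, acetylation (Ac2O, DMAP) gives the acetate F6. Borylation with B2pin2 (Pd2(dba)3 cat., toluene) gives the 2-(methoxycarbonyl)allylboronate F7, with C8 cis to CH2B. Its allylboration of 17 runs through a closed chair and is catalysed by a matched BINOL-derived phosphoric acid that selects the aldehyde face. Acid-induced lactonisation then comes back to the route at 19.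

**Step 9.**
- What may go wrong: reduction of the aldehyde by unconsumed hydride; metalation of the terminal alkyne; or O8-to-O7 silyl migration in the aluminium alkoxide.
- Fallback: amine organocatalysis replaces the stoichiometric vinylmetal. Setting out from 10, the Morita–Baylis–Hillman reaction with methyl acrylate (DABCO, dioxane/H2O, rt) forms the same C7–C11 bond under protic, almost neutral conditions and comes back to the route at 13. No new compound is made.

Further compounds
F1 | step 20 | (Z)-allylic alcohol, 26 with CH2OH in place of iodine | C=C1C(=O)O[C@@H](/C=C(/C)CO)[C@H]1[C@H](OC(=O)/C(=C/C)COC(C)=O)[C@@H]2OC(C)(C)O[C@@]2(C)C#C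
F2 | step 20 | (Z)-enal, C3 aldehyde | C=C1C(=O)O[C@@H](/C=C(/C)C=O)[C@H]1[C@H](OC(=O)/C(=C/C)COC(C)=O)[C@@H]2OC(C)(C)O[C@@]2(C)C#C
F3 | step 20 | (Z)-enal iodoalkyne | C=C1C(=O)O[C@@H](/C=C(/C)C=O)[C@H]1[C@H](OC(=O)/C(=C/C)COC(C)=O)[C@@H]2OC(C)(C)O[C@@]2(C)C#CI
F4 | step 20 | ten-membered C3 propargylic alcohol, 9,10-acetonide, both C3 epimers | C=C1C(=O)O[C@H]2/C=C(/C)C(O)C#C[C@]3(C)OC(C)(C)O[C@H]3[C@@H](OC(=O)/C(=C/C)COC(C)=O)[C@@H]12
F5 | step 20 | ten-membered ynone, 9,10-acetonide | C=C1C(=O)O[C@H]2/C=C(/C)C(=O)C#C[C@]3(C)OC(C)(C)O[C@H]3[C@@H](OC(=O)/C(=C/C)COC(C)=O)[C@@H]12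
F6 | step 13 | C7 acetate of 13 | C#C[C@]1(C)OC(C)(C)O[C@H]1[C@@H](O[Si](CC)(CC)CC)C(OC(C)=O)C(=C)C(=O)OC
F7 | step 13 | pinacol allylboronate, 14 with Bpin in place of bromine and the same alkene geometry | C#C[C@]1(C)OC(C)(C)O[C@H]1[C@@H](O[Si](CC)(CC)CC)/C=C(\CB2OC(C)(C)C(C)(C)O2)C(=O)OC
F0 | step 9 | none | none
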